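The flavone is cut at the C4–C4a bond of the pyranone (ring C). On ring A the carbon that becomes C4a is the only unsubstituted position ortho to the ring oxygen O1. It also lies ortho to the C5 oxygen and para to the C7 oxygen, so a tethered acyl electrophile can only attack there and meets a strongly activated site. The key step closes ring C by intramolecular Friedel–Crafts acylation of acid 15, an (E)-β-aryloxy-α-methoxycinnamic acid that already carries O1–C2, the C3 methoxy group, ring B and every oxygen substituent, with the three future phenols as benzyl ethers. A single hydrogenolysis then gives the target.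

Key step: step 10

Remark on the chemistry: in 13–16 the descriptor E places the ester or carboxyl group cis to the triflate or aryloxy group, which is the only geometry from which ring C can close, so it is set deliberately in steps 7 and 8. Compound 12 is racemic and its stereocentre disappears in step 7. The target has no stereocentre.

Step 1
Reactants: 1 3-hydroxy-4,5-dimethoxybenzaldehyde
Product: 2 3,4-dimethoxy-5-(methoxymethoxy)benzaldehyde
Conditions: NaH, DMF, 0 °C; MOMCl, 0 °C → rt
Reagents that add atoms: chloromethyl methyl ether, COCCl
Why: Williamson-type O-alkylation of the sodium phenoxide masks the future O1 phenol as a methoxymethyl acetal that should withstand peracid, carbonate base and benzylation.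

Step 2
Reactants: 2 3,4-dimethoxy-5-(methoxymethoxy)benzaldehyde
Product: 4 3,4-dimethoxy-5-(methoxymethoxy)phenol, via aryl formate 3 (not isolated)
Conditions: mCPBA, CH2Cl2, 0 °C → rt; then K2CO3 (cat.), MeOH, rt
Reagents that add atoms: 3-chloroperoxybenzoic acid, O=C(OO)c1cccc(Cl)c1
Why: Baeyer–Villiger oxidation of the aldehyde (the peracid form of the Dakin oxidation) should proceed by migration of the aryl group, favoured by its para methoxy group, and the resulting formate is cleaved by mild methanolysis without touching the acetal.

Step 3
Reactants: 4 3,4-dimethoxy-5-(methoxymethoxy)phenol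
Product: 5 5-(benzyloxy)-1,2-dimethoxy-3-(methoxymethoxy)benzene
Conditions: BnBr, K2CO3, DMF, rt
Reagents that add atoms: benzyl bromide, BrCc1ccccc1
Why: Williamson ether synthesis on the only free phenol places the benzyl group on the oxygen that becomes the C5 oxygen of the flavone.

Step 4
Reactants: 5 5-(benzyloxy)-1,2-dimethoxy-3-(methoxymethoxy)benzene
Product: 6 5-(benzyloxy)-2,3-dimethoxyphenol
Conditions: HCl (cat.), MeOH, 40 °C
Reagents that add atoms: none
Why: Acid-catalysed acetal methanolysis should remove the methoxymethyl group selectively, since benzyl and methyl aryl ethers are inert to dilute methanolic acid.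

Step 5
Reactants: 7 2,3-dihydroxybenzoic acid
Product: 9 2,3-bis(benzyloxy)benzoic acid, via benzyl ester 8 (not isolated)
Conditions: BnBr, K2CO3, acetone, reflux; then NaOH, MeOH/H2O, reflux; then HCl
Reagents that add atoms: benzyl bromide, BrCc1ccccc1; sodium hydroxide, [Na+].[OH-] (supplies the carboxyl OH oxygen)
Why: Exhaustive Williamson benzylation followed by saponification of the benzyl ester should leave both catechol oxygens protected and the carboxyl group free.

Step 6
Reactants: 9 2,3-bis(benzyloxy)benzoic acid; 10 methyl methoxyacetate
Product: 12 methyl 3-[2,3-bis(benzyloxy)phenyl]-2-methoxy-3-oxopropanoate (racemic), via acid chloride 11 (not isolated)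
Conditions: (COCl)2, DMF (cat.), CH2Cl2, rt, evaporate; then 10 (2.2 equiv), LiN(iPr)2 (2.2 equiv), THF, −78 °C; 1 M HCl
Reagents that add atoms: none
Why: Claisen-type C-acylation of the lithium enolate of 10 by the aroyl chloride should give the α-methoxy β-keto ester; the second equivalent of enolate deprotonates the product and so prevents a second acylation, and the new stereocentre is formed racemic and is removed in step 7.

Step 7
Reactants: 12 methyl 3-[2,3-bis(benzyloxy)phenyl]-2-methoxy-3-oxopropanoate
Product: 13 methyl (E)-3-[2,3-bis(benzyloxy)phenyl]-2-methoxy-3-{[(trifluoromethyl)sulfonyl]oxy}prop-2-enoate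
Conditions: NaH, CH2Cl2, 0 °C; then (CF3SO2)2O, 0 °C
Reagents that add atoms: trifluoromethanesulfonic anhydride, O=S(=O)(OS(=O)(=O)C(F)(F)F)C(F)(F)F
Why: O-sulfonylation of the sodium-chelated, U-shaped β-keto ester enolate should place the triflate cis to the ester group, which corresponds to the E enol triflate.

Step 8
Reactants: 13 methyl (E)-3-[2,3-bis(benzyloxy)phenyl]-2-methoxy-3-{[(trifluoromethyl)sulfonyl]oxy}prop-2-enoate; 6 5-(benzyloxy)-2,3-dimethoxyphenol
Product: 14 methyl (E)-3-[5-(benzyloxy)-2,3-dimethoxyphenoxy]-3-[2,3-bis(benzyloxy)phenyl]-2-methoxyprop-2-enoate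
Conditions: Cs2CO3, MeCN, rt → 50 °C
Reagents that add atoms: none
Why: Nucleophilic vinylic substitution by addition–elimination: the phenoxide adds to the β-carbon activated by the ester and the triflate, and triflate should leave from the ester enolate faster than the C–C bond rotates, so the aryloxy group is expected to stay cis to the ester (E); any minor Z isomer is removed by chromatography.

Step 9
Reactants: 14 methyl (E)-3-[5-(benzyloxy)-2,3-dimethoxyphenoxy]-3-[2,3-bis(benzyloxy)phenyl]-2-methoxyprop-2-enoate
Product: 15 (E)-3-[5-(benzyloxy)-2,3-dimethoxyphenoxy]-3-[2,3-bis(benzyloxy)phenyl]-2-methoxyprop-2-enoic acid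
Conditions: LiOH·H2O, THF/H2O, rt → 45 °C; then 1 M HCl, 0 °C, pH 3
Reagents that add atoms: lithium hydroxide, [Li+].[OH-] (supplies the carboxyl OH oxygen)
Why: Saponification by acyl substitution at the ester carbonyl, which is more accessible than the fully substituted β-carbon; the methanol-free medium avoids exchange of the aryloxy group by methoxide, and cold, mild acidification should preserve the enol ether and its geometry.

Step 10
Reactants: 15 (E)-3-[5-(benzyloxy)-2,3-dimethoxyphenoxy]-3-[2,3-bis(benzyloxy)phenyl]-2-methoxyprop-2-enoic acid
Product: 17 5-(benzyloxy)-2-[2,3-bis(benzyloxy)phenyl]-3,7,8-trimethoxy-4H-chromen-4-one, via mixed trifluoroacetic anhydride 16 (not isolated)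
Conditions: (CF3CO)2O, CH2Cl2, 0 °C → rt
Reagents that add atoms: none
Why: The anhydride turns the carboxyl group of 15 into mixed anhydride 16, which ionises, helped by the CF3CO2H set free, towards an acylium ion stabilised by the methoxy and aryloxy donors on the alkene; this electrophile attacks the ring A carbon that becomes C4a, and loss of a proton from the arenium ion forms the C4–C4a bond. The closest known reaction type is the Ruhemann ring closure of β-aryloxyacrylic and β-aryloxycinnamic acids to chromones and flavones, an intramolecular Friedel–Crafts acylation that the same anhydride also brings about when 2-aryloxybenzoic acids are closed to xanthones. Ring C closes in a 6-exo-trig mode at the acyl carbon of 16 (6-exo-dig if the free acylium ion reacts), with the nucleophilic C8a=C4a π bond inside the new ring. No stereocentre is formed, and the E alkene of 15 becomes the endocyclic C2=C3 bond. The step needs site selectivity and chemoselectivity: the O1 tether can deliver the acyl carbon only to C4a, which is ortho to O1 and to the C5 benzyloxy group and para to the C7 methoxy group, while the E geometry holds the carboxyl group cis to the aryloxy group and away from ring B, so neither indenone formation at C6' nor lactonisation onto the 2'-benzyloxy oxygen should compete. The absence of a Lewis acid and the low temperature should leave the three benzyl ethers in place.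

Step 11
Reactants: 17 5-(benzyloxy)-2-[2,3-bis(benzyloxy)phenyl]-3,7,8-trimethoxy-4H-chromen-4-one
Product: 18 2-(2,3-dihydroxyphenyl)-5-hydroxy-3,7,8-trimethoxy-4H-chromen-4-one (5,2',3'-trihydroxy-3,7,8-trimethoxyflavone)
Conditions: H2 (1 atm), 10% Pd/C, EtOAc/MeOH, rt
Reagents that add atoms: none
Why: Catalytic hydrogenolysis should cleave the three benzylic C–O bonds, while the methyl ethers and the tetrasubstituted, conjugated C2=C3 bond of the pyranone are not expected to react at atmospheric pressure and room temperature.

Compound list
1 | 3-hydroxy-4,5-dimethoxybenzaldehyde | COc1cc(C=O)cc(O)c1OC | starting material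
2 | 3,4-dimethoxy-5-(methoxymethoxy)benzaldehyde | COCOc1cc(C=O)cc(OC)c1OC | intermediate
3 | 3,4-dimethoxy-5-(methoxymethoxy)phenyl formate | COCOc1cc(OC=O)cc(OC)c1OC | intermediate
4 | 3,4-dimethoxy-5-(methoxymethoxy)phenol | COCOc1cc(O)cc(OC)c1OC | intermediate
5 | 5-(benzyloxy)-1,2-dimethoxy-3-(methoxymethoxy)benzene | COCOc1cc(OCc2ccccc2)cc(OC)c1OC | intermediate
6 | 5-(benzyloxy)-2,3-dimethoxyphenol | COc1cc(OCc2ccccc2)cc(O)c1OC | intermediate
7 | 2,3-dihydroxybenzoic acid | O=C(O)c1cccc(O)c1O | starting material
8 | benzyl 2,3-bis(benzyloxy)benzoate | O=C(OCc1ccccc1)c1cccc(OCc2ccccc2)c1OCc1ccccc1 | intermediate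
9 | 2,3-bis(benzyloxy)benzoic acid | O=C(O)c1cccc(OCc2ccccc2)c1OCc1ccccc1 | intermediate
10 | methyl methoxyacetate | COCC(=O)OC | starting material
11 | 2,3-bis(benzyloxy)benzoyl chloride | O=C(Cl)c1cccc(OCc2ccccc2)c1OCc1ccccc1 | intermediate
12 | methyl 3-[2,3-bis(benzyloxy)phenyl]-2-methoxy-3-oxopropanoate (racemic) | COC(=O)C(OC)C(=O)c1cccc(OCc2ccccc2)c1OCc1ccccc1 | intermediate
13 | methyl (E)-3-[2,3-bis(benzyloxy)phenyl]-2-methoxy-3-{[(trifluoromethyl)sulfonyl]oxy}prop-2-enoate | CO/C(C(=O)OC)=C(/OS(=O)(=O)C(F)(F)F)c1cccc(OCc2ccccc2)c1OCc1ccccc1 | intermediate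
14 | methyl (E)-3-[5-(benzyloxy)-2,3-dimethoxyphenoxy]-3-[2,3-bis(benzyloxy)phenyl]-2-methoxyprop-2-enoate | CO/C(C(=O)OC)=C(/Oc1cc(OCc2ccccc2)cc(OC)c1OC)c1cccc(OCc2ccccc2)c1OCc1ccccc1 | intermediate
15 | (E)-3-[5-(benzyloxy)-2,3-dimethoxyphenoxy]-3-[2,3-bis(benzyloxy)phenyl]-2-methoxyprop-2-enoic acid | CO/C(C(=O)O)=C(/Oc1cc(OCc2ccccc2)cc(OC)c1OC)c1cccc(OCc2ccccc2)c1OCc1ccccc1 | intermediate
16 | (E)-3-[5-(benzyloxy)-2,3-dimethoxyphenoxy]-3-[2,3-bis(benzyloxy)phenyl]-2-methoxyprop-2-enoic trifluoroacetic anhydride | CO/C(C(=O)OC(=O)C(F)(F)F)=C(/Oc1cc(OCc2ccccc2)cc(OC)c1OC)c1cccc(OCc2ccccc2)c1OCc1ccccc1 | intermediate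
17 | 5-(benzyloxy)-2-[2,3-bis(benzyloxy)phenyl]-3,7,8-trimethoxy-4H-chromen-4-one | COc1cc(OCc2ccccc2)c2c(=O)c(OC)c(-c3cccc(OCc4ccccc4)c3OCc3ccccc3)oc2c1OC | intermediate
18 | 2-(2,3-dihydroxyphenyl)-5-hydroxy-3,7,8-trimethoxy-4H-chromen-4-one | COc1cc(O)c2c(=O)c(OC)c(-c3cccc(O)c3O)oc2c1OC | target

Total step count: 11.
Longest linear sequence: 8 steps (steps 1, 2, 3, 4, 8, 9, 10, 11, from 1 to 18). The ring B branch (steps 5, 6, 7) joins at step 8.

Steps most likely to fail

Step 10. The benzyl groups, above all the one peri to the new carbonyl, may be lost or may migrate under the acid that builds up. Ring A may be trifluoroacetylated at the position para to O1. The donor-stabilised mixed anhydride may ionise too slowly. The fallback sets out from phenol 6 and β-keto ester 12 and reverses the order of bond formation. The two are heated together without acid, neat or in diphenyl ether at about 240 °C (Mentzer pyrone synthesis). Thermal C-acylation of 6 at its only free ortho position by the ester group of 12, with loss of methanol, should give 1-[6-(benzyloxy)-2-hydroxy-3,4-dimethoxyphenyl]-3-[2,3-bis(benzyloxy)phenyl]-2-methoxypropane-1,3-dione F1. F1 is not isolated and cyclodehydrates through O1–C2 closure to flavone 17, where the route is rejoined.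

Step 8. The phenoxide may attack the sulfur of the triflate, transferring the triflyl group and returning the β-keto ester. Addition at the fully substituted β-carbon may be slow. Bond rotation in the adduct may erode the alkene geometry. The fallback sets out from 13 and 6 and returns at 14 by C–O cross-coupling, which replaces addition–elimination by oxidative addition of the vinyl triflate to zerovalent palladium followed by C–O reductive elimination (Pd2(dba)3, 2-(di-tert-butylphosphino)biphenyl, K3PO4, toluene, 80 °C). No new compound is formed (F0).

Step 9. Hydroxide may add at the β-carbon and expel the aryloxide, cleaving the vinylogous carbonate back to phenol 6, or may scramble the alkene geometry by reversible addition. The fallback sets out from 14 and returns at 15 by dealkylative ester cleavage. LiI in refluxing EtOAc attacks the ester methyl carbon (SN2, alkyl–oxygen fission), so no oxygen nucleophile meets the β-carbon, and the lithium carboxylate is acidified in the cold to 15. No new compound is formed (F0).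

Further compounds
F1 | step 10 | 1-[6-(benzyloxy)-2-hydroxy-3,4-dimethoxyphenyl]-3-[2,3-bis(benzyloxy)phenyl]-2-methoxypropane-1,3-dione | COC(C(=O)c1c(O)c(OC)c(OC)cc1OCc1ccccc1)C(=O)c1cccc(OCc2ccccc2)c1OCc1ccccc1
F0 | step 8 | none | none
F0 | step 9 | none | none
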